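**Plan**
- Retrosynthesis: the two norbornene bonds C1–C13′ and C3–C11′ are cut first (Diels–Alder) to give a 2-silyloxyguaia-1(5),3-dien-6-one and the seco-eudesmanolide methylene lactone 34. Then C13 and the C12–O lactone bond are removed, and last the hydroazulene bonds C1–C5 and C7–C8 are cut as a furan–oxyallyl (4+3) cycloaddition.
- Enabling feature: C8 (lactone O–CH) and the quaternary bridgehead C1 stand 1,4 across the seven-membered ring with C9 and the methyl-bearing C10 between them. This is a 2,5-bridged 3-methylfuran, and C1 is also the first atom of the five-membered ring.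
- Forward order: acylation of 3-methylfuran, carbinol, α-chloro ketone; the (4+3) step closes the five-membered ring, the seven-membered ring and the C1–O–C8 bridge together. C4–C5 dehydrogenation and the acetate arm follow; bridge opening releases the cyclopentadiene, which 34 traps to close the norbornene. Lactone closure, C6 deoxygenation, methylenation and acetylation finish the route.
- Stereochemistry: C2 from asymmetric transfer hydrogenation; C1 and C8 relayed from C2 in the (4+3) step; C7 and C10 from exo-face hydrogenation; C1, C3 and C11′ from the Diels–Alder step. In 34: C4′ from (R)-citronellal, C8′ from a reagent-controlled aldol, C7′ by cis ring fusion, C10′ by convex-face methyl addition.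

Key step: step 7

Remark: guaiane locants (C1–C15) are used for the guaianolide half and primed eudesmane locants (C1′–C15′) for the seco-eudesmanolide half; 8, 9, 26, 39 and 40 are carried as epimer mixtures at centres that are erased later, and hemiester 1 is taken as purchasable.

Step 1
Reactants: 1 methyl hydrogen (R)-3-methylglutarate; 2 3-methylfuran
Product: 4 methyl (3R)-3-methyl-5-(3-methylfuran-2-yl)-5-oxopentanoate, via acid chloride 3 (not isolated)
Conditions: (COCl)2, DMF (cat.), CH2Cl2, 0 °C to rt; then 2, SnCl4, CH2Cl2, −78 °C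
Reagents that add atoms: none
Why: Friedel–Crafts acylation of 3-methylfuran should go to the α-carbon next to the methyl group, the more electron-rich α-position, and SnCl4 at low temperature limits polymerisation of the furan.

Step 2
Reactants: 4 keto ester
Product: 5 methyl (3R,5R)-5-hydroxy-3-methyl-5-(3-methylfuran-2-yl)pentanoate
Conditions: RuCl(p-cymene)[(R,R)-TsDPEN] (1 mol %), HCO2H/Et3N (5:2), CH2Cl2, rt
Reagents that add atoms: none
Why: asymmetric transfer hydrogenation of 2-acylfurans follows the aryl ketone model, so the (R,R)-catalyst should set the (R)-carbinol at C2 (the (S,S)-catalyst would be taken if the sense proved opposite), and the ester is untouched.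

Step 3
Reactants: 5 hydroxy ester
Product: 6 methyl (3R,5R)-5-[(tert-butyldimethylsilyl)oxy]-3-methyl-5-(3-methylfuran-2-yl)pentanoate
Conditions: t-BuMe2SiCl, imidazole, DMF, 0 °C to rt, directly on crude 5
Reagents that add atoms: tert-butyldimethylsilyl chloride CC(C)(C)[Si](C)(C)Cl
Why: standard silylation of a secondary alcohol, done at once so that the δ-hydroxy ester cannot lactonise.

Step 4
Reactants: 6 silyl ether ester
Product: 7 (3R,5R)-5-[(tert-butyldimethylsilyl)oxy]-N-methoxy-N,3-dimethyl-5-(3-methylfuran-2-yl)pentanamide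
Conditions: MeNH(OMe)·HCl, i-PrMgCl, THF, −20 °C
Reagents that add atoms: N,O-dimethylhydroxylamine hydrochloride CNOC.Cl
Why: the magnesium amide of N,O-dimethylhydroxylamine converts methyl esters into Weinreb amides (ester aminolysis) without touching the silyl ether or the furan.

Step 5
Reactants: 7 Weinreb amide
Product: 8 (3R,5R)-5-[(tert-butyldimethylsilyl)oxy]-2-chloro-N-methoxy-N,3-dimethyl-5-(3-methylfuran-2-yl)pentanamide (C2 epimers)
Conditions: LiN(i-Pr)2, THF, −78 °C; N-chlorosuccinimide, −78 °C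
Reagents that add atoms: N-chlorosuccinimide O=C1CCC(=O)N1Cl
Why: electrophilic chlorination of the amide enolate places chlorine at the only enolisable carbon, so the regiochemistry of the later chloro ketone is fixed here; the new C–Cl centre forms as a mixture and is lost on ionisation in step 7.

Step 6
Reactants: 8 chloro amide
Product: 9 (4R,6R)-6-[(tert-butyldimethylsilyl)oxy]-3-chloro-4-methyl-6-(3-methylfuran-2-yl)hexan-2-one (C3 epimers)
Conditions: MeMgBr, THF, −78 to −20 °C
Reagents that add atoms: methylmagnesium bromide C[Mg]Br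
Why: Weinreb ketone synthesis, in which the chelated tetrahedral intermediate prevents a second addition and α-chloro Weinreb amides are known to give α-chloro ketones.

Step 7
Reactants: 9 α-chloro methyl ketone
Product: 11 2-[(tert-butyldimethylsilyl)oxy]-1,8-epoxy-11,12,13-trinorguai-9-en-6-one (oxygen-bridged hydroazulenone), via oxyallyl cation 10 (not isolated)
Conditions: Et3N (2 equiv), CF3CH2OH, 0.02 M, 0 °C to rt
Reagents that add atoms: none
Why: Triethylamine enolises the ketone toward its methyl group and chloride leaves in the ionising solvent to give oxyallyl cation 10, which adds across the two α-carbons of the tethered furan and forms C1–C5 and C7–C8; the closest known reaction is the intramolecular (4+3) cycloaddition of amine-generated oxyallyl cations with furans. The five-membered ring closes through the three-atom tether in a 5-exo sense onto the tether-bearing furan carbon, the seven-membered ring closes when the methyl-derived cation terminus bonds to the other furan α-carbon, and the furan oxygen thereby becomes the one-atom bridge of an 8-oxabicyclo[3.2.1]octenone. C1 and C8 are set together because the cation adds to one furan face, and that face is chosen by the C2 carbinol: to avoid allylic 1,3-strain with the furan 3-methyl group the carbinol hydrogen lies in the furan plane next to the methyl, the tether rises to one face and the silyloxy group points to the other, so the bridge forms cis to the silyloxy group. C5 follows from the compact, tether-enforced transition state with the C4 methyl pseudo-equatorial and is erased later together with C4. The step needs ionisation and ring closure to outrun solvent capture of the cation and substitution of the chloride, which the intramolecular furan and high dilution should secure, and it needs the facial relay just described, which the 3-methyl group secures.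

Step 8
Reactants: 11 cycloadduct
Product: 12 2-[(tert-butyldimethylsilyl)oxy]-1,8-epoxy-11,12,13-trinorguaia-4,9-dien-6-one
Conditions: IBX (1.3 equiv), DMSO/fluorobenzene, 70 °C
Reagents that add atoms: none
Why: IBX dehydrogenation of a ketone through its enol can only give the C4–C5 enone here, because unsaturation from C7 would have to end at the bridgehead C8 (Bredt's rule).

Step 9
Reactants: 12 enone; 13 ethyl glyoxylate
Product: 16 ethyl (E)-2-[(tert-butyldimethylsilyl)oxy]-1,8-epoxy-6-oxo-13-norguaia-4,7(11),9-trien-12-oate, via aldol adduct 14 (not isolated), via mesylate 15 (not isolated)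
Conditions: LiN(SiMe3)2, THF, −78 °C; 13, −78 °C; then MeSO2Cl, Et3N, −78 to 0 °C
Reagents that add atoms: none
Why: kinetic α′-deprotonation of the enone at C7, aldol addition to the glyoxylate and mesylation–elimination amount to an aldol condensation, and the lithium enolate of an 8-oxabicyclo[3.2.1]octan-3-one is known to hold its bridge at −78 °C.

Step 10
Reactants: 16 trienone ester
Product: 17 ethyl 2-[(tert-butyldimethylsilyl)oxy]-1,8-epoxy-6-oxo-13-norguai-4-en-12-oate (H-7 and H-10 cis to the oxygen bridge)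
Conditions: H2 (1 atm), Pd/C (palladium on carbon), EtOAc, rt, stopped after two equivalents of H2
Reagents that add atoms: none
Why: heterogeneous hydrogenation should reduce the strained C9–C10 alkene and the activated exocyclic C7–C11 alkene from the exo face (the side of the oxygen bridge), which puts the C10 methyl and the C7 acetate arm anti to the bridge as the target requires, while the hindered tetrasubstituted enone alkene reacts more slowly.

Step 11
Reactants: 18 (R)-citronellal
Product: 19 (4R)-4,8-dimethylnon-7-en-2-ol (C2 epimers)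
Conditions: MeMgBr, Et2O, 0 °C
Reagents that add atoms: methylmagnesium bromide C[Mg]Br
Why: Grignard addition to the aldehyde; the new carbinol centre is oxidised away in step 14 and the C4′ stereocentre of citronellal is not touched.

Step 12
Reactants: 19 carbinol
Product: 20 (4R)-4-methylheptane-1,6-diol (C6 epimers)
Conditions: O3, CH2Cl2/MeOH, −78 °C; then NaBH4, −78 °C to rt
Reagents that add atoms: ozone [O-][O+]=O
Why: ozonolysis of the only alkene with reductive work-up turns the isopropylidene end into the primary alcohol that becomes C1′.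

Step 13
Reactants: 20 diol
Product: 21 (4R)-7-[(tert-butyldiphenylsilyl)oxy]-4-methylheptan-2-ol (C2 epimers)
Conditions: t-BuPh2SiCl (1.0 equiv), imidazole, CH2Cl2, −20 to 0 °C
Reagents that add atoms: tert-butyldiphenylsilyl chloride CC(C)(C)[Si](Cl)(c1ccccc1)c1ccccc1
Why: the bulky silyl chloride silylates the primary alcohol in preference to the secondary one, and this ether survives the aqueous acid of step 17.

Step 14
Reactants: 21 secondary alcohol
Product: 22 (4R)-7-[(tert-butyldiphenylsilyl)oxy]-4-methylheptan-2-one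
Conditions: Dess–Martin periodinane, NaHCO3, CH2Cl2, rt
Reagents that add atoms: none
Why: Dess–Martin oxidation of a secondary alcohol to the methyl ketone under buffered, neutral conditions.

Step 15
Reactants: 22 methyl ketone; 23 ethyl (E)-4-oxobut-2-enoate
Product: 25 ethyl (2E,4S,8R)-11-[(tert-butyldiphenylsilyl)oxy]-4-hydroxy-8-methyl-6-oxoundec-2-enoate, via boron enolate 24 (not isolated)
Conditions: (+)-Ipc2BCl, Et3N, Et2O, 0 °C; 23, −78 to −20 °C; then H2O2, pH 7 buffer, MeOH
Reagents that add atoms: none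
Why: the diisopinocampheylboron enolate forms on the methyl side and adds to the aldehyde (boron aldol reaction of a methyl ketone) under reagent control of the aldehyde face, which sets C8′; the (−)-reagent would be taken if the sense proved opposite.

Step 16
Reactants: 25 hydroxy enoate
Product: 26 ethyl (4S,8R)-11-[(tert-butyldiphenylsilyl)oxy]-3-(1,3-dioxolan-2-yl)-4-hydroxy-8-methyl-6-oxoundecanoate (C3 epimers)
Conditions: 1,3-dioxolane (solvent), benzophenone (0.2 equiv), hν (350 nm), rt
Reagents that add atoms: 1,3-dioxolane C1COCO1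
Why: photosensitised hydrogen abstraction gives the nucleophilic 1,3-dioxolan-2-yl radical, which adds to the β-carbon of the enoate (radical conjugate addition, known for γ-oxygenated enoates and butenolides) and so places a masked formyl group on C7′; the C7′ configuration is corrected in step 17.

Step 17
Reactants: 26 dioxolane adduct
Product: 29 (3aR,7aS)-5-[(2R)-5-[(tert-butyldiphenylsilyl)oxy]pentan-2-yl]-3a,7a-dihydro-1-benzofuran-2,6(3H,7H)-dione (cis-fused), via lactone acetal 27 (not isolated), via keto aldehyde 28 (not isolated)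
Conditions: 2 M HCl, THF, rt; then (PhCH2)2NH2 O2CCF3 (cat.), benzene, 50 °C
Reagents that add atoms: none
Why: acid closes the γ-lactone and frees the aldehyde, and the mild ammonium salt then effects the intramolecular aldol condensation of the ketone α-carbon C5′ onto the aldehyde C6′; C7′ is epimerisable α to the aldehyde and the ring fusion should settle as the more stable cis-fused bicycle, while the β-acyloxy ketone is spared strong base.

Step 18
Reactants: 29 enone lactone
Product: 30 (3aR,6R,7aS)-5-[(2R)-5-[(tert-butyldiphenylsilyl)oxy]pentan-2-yl]-6-hydroxy-6-methyl-3a,6,7,7a-tetrahydro-1-benzofuran-2(3H)-one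
Conditions: MeLi, CeCl3, THF, −78 °C
Reagents that add atoms: methyllithium [Li]C
Why: the weakly basic organocerium reagent adds 1,2 to the enone ketone from the convex face of the cis-fused bicycle, which puts the C10′ hydroxyl cis to the lactone oxygen, and it leaves the lactone and the β-acyloxy ketone unharmed.

Step 19
Reactants: 30 tertiary alcohol
Product: 31 triethylsilyl ether of 30 at O-10′
Conditions: Et3SiOTf, 2,6-lutidine, CH2Cl2, −78 to 0 °C
Reagents that add atoms: triethylsilyl trifluoromethanesulfonate CC[Si](CC)(CC)OS(=O)(=O)C(F)(F)F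
Why: silyl triflates silylate hindered tertiary alcohols, and the ether protects the allylic carbinol from the enolate and Lewis acid steps that follow.

Step 20
Reactants: 31 silyl-protected lactone
Product: 34 (3aS,6R,7aS)-5-[(2R)-5-[(tert-butyldiphenylsilyl)oxy]pentan-2-yl]-6-methyl-3-methylidene-6-[(triethylsilyl)oxy]-3a,6,7,7a-tetrahydro-1-benzofuran-2(3H)-one, via Mannich base 32 (not isolated), via ammonium iodide 33 (not isolated)
Conditions: LiN(i-Pr)2, THF, −78 °C; CH2=NMe2 I, −78 °C to rt; MeI, MeOH; aq. NaHCO3, CH2Cl2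
Reagents that add atoms: Eschenmoser's salt C=[N+](C)C.[I-]
Why: Mannich reaction of the lactone enolate with Eschenmoser's salt, quaternisation and elimination is the standard α-methylenation of γ-butyrolactones, and the lactone α-CH2 is the only acidic position.

Step 21
Reactants: 17 keto ester; 34 methylene lactone
Product: 36 Diels–Alder adduct (bonds C1–C13′ and C3–C11′; 8-O-trimethylsilyl, 2-O-tert-butyldimethylsilyl, ethyl C12 ester, 4-en-6-one), via silyloxy cyclopentadiene 35 (not isolated)
Conditions: Me3SiOTf (1.3 equiv), Et3N (2 equiv), 34 (1.5 equiv) present from the start, CH2Cl2 (0.5 M), −40 °C to rt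
Reagents that add atoms: trimethylsilyl trifluoromethanesulfonate C[Si](C)(C)OS(=O)(=O)C(F)(F)F
Why: Proposed new method: O-silylation of the enone and loss of a C3 proton should give the extended silyl dienol ether, silylation of the bridge oxygen then lets the tertiary C1–O bond ionise with push from that dienol ether, and the resulting 2-acylcyclopentadiene 35 (C1=C5, C3=C4) is trapped at once by 34 in an endo Diels–Alder reaction that joins CH2-13′ to the fully substituted C1 and the quaternary C11′ to C3, on the diene face syn to the C2 silyloxy group and anti to the C10 methyl and on the convex face of the cis-fused lactone; the closest known reactions are the silyl triflate–amine β-elimination opening of 8-oxabicyclo[3.2.1]octan-3-ones and the syn-selective Diels–Alder reactions of 5-oxygenated cyclopentadienes with α-methylene lactones.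

Step 22
Reactants: 36 Diels–Alder adduct
Product: 38 12,8-lactone of the adduct (trans-fused γ-lactone; 4-en-6-one), via hydroxy ester 37 (not isolated)
Conditions: PPTS, MeOH, rt; then PPTS, toluene, 60 °C
Reagents that add atoms: none
Why: mild acid methanolysis removes only the trimethylsilyl ether and the freed C8 hydroxyl lactonises onto the trans-disposed ester arm (acid-catalysed lactonisation) without enolising C7.

Step 23
Reactants: 38 enone lactone
Product: 39 C6 allylic alcohol (C6 epimers)
Conditions: NaBH4, CeCl3·7H2O, MeOH/CH2Cl2, −78 °C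
Reagents that add atoms: none
Why: Luche reduction gives 1,2-reduction of the enone and is selective for the ketone over both lactones.

Step 24
Reactants: 39 allylic alcohol
Product: 40 O-6 imidazol-1-ylthiocarbonyl derivative of 39
Conditions: 1,1′-thiocarbonyldiimidazole, DMAP (cat.), ClCH2CH2Cl, 60 °C
Reagents that add atoms: 1,1′-thiocarbonyldiimidazole S=C(n1ccnc1)n1ccnc1
Why: acylation of the only free hydroxyl gives the thiocarbonyl derivative needed for radical deoxygenation.

Step 25
Reactants: 40 thiocarbonyl derivative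
Product: 41 6-deoxy compound (C6 methylene, C4=C5 retained)
Conditions: Bu3SnH, AIBN, toluene, 90 °C
Reagents that add atoms: none
Why: Barton–McCombie deoxygenation; the allylic radical should take hydrogen at the less hindered secondary terminus C6, which keeps the tetrasubstituted C4=C5 alkene in place.

Step 26
Reactants: 41 lactone
Product: 44 13-methylidene lactone (tris-silyl ether of the triol 45), via Mannich base 42 (not isolated), via ammonium iodide 43 (not isolated)
Conditions: LiN(i-Pr)2, THF, −78 °C; CH2=NMe2 I, −78 °C to rt; MeI, MeOH; aq. NaHCO3, CH2Cl2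
Reagents that add atoms: Eschenmoser's salt C=[N+](C)C.[I-]
Why: the same Mannich–elimination α-methylenation as in step 20; the spiro lactone has no α-hydrogen and no ester with α-hydrogens is present, so only C11 is deprotonated.

Step 27
Reactants: 44 tris-silyl ether
Product: 45 triol (2-OH, 10′-OH, 1′-OH)
Conditions: HF·pyridine, pyridine, THF, 0 °C to rt
Reagents that add atoms: none
Why: buffered hydrogen fluoride cleaves all three silyl ethers (fluoride desilylation) without adding to the α-methylene lactones.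

Step 28
Reactants: 45 triol
Product: 46 CNP0257312.1
Conditions: Ac2O, pyridine, DMAP (cat.), CH2Cl2, 0 °C
Reagents that add atoms: acetic anhydride CC(=O)OC(C)=O
Why: acetylation of the primary and the secondary alcohol, while the hindered tertiary allylic alcohol at C10′ should stay free under these mild conditions.

**Compound list**

1 | methyl hydrogen (R)-3-methylglutarate, (3R)-5-methoxy-3-methyl-5-oxopentanoic acid | OC(=O)C[C@@H](C)CC(=O)OC | starting material
2 | 3-methylfuran | Cc1ccoc1 | starting material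
3 | methyl (3S)-5-chloro-3-methyl-5-oxopentanoate | ClC(=O)C[C@@H](C)CC(=O)OC | intermediate (not isolated)
4 | methyl (3R)-3-methyl-5-(3-methylfuran-2-yl)-5-oxopentanoate | Cc1ccoc1C(=O)C[C@@H](C)CC(=O)OC | intermediate
5 | methyl (3R,5R)-5-hydroxy-3-methyl-5-(3-methylfuran-2-yl)pentanoate | Cc1ccoc1[C@H](O)C[C@@H](C)CC(=O)OC | intermediate
6 | methyl (3R,5R)-5-[(tert-butyldimethylsilyl)oxy]-3-methyl-5-(3-methylfuran-2-yl)pentanoate | Cc1ccoc1[C@H](O[Si](C)(C)C(C)(C)C)C[C@@H](C)CC(=O)OC | intermediate
7 | (3R,5R)-5-[(tert-butyldimethylsilyl)oxy]-N-methoxy-N,3-dimethyl-5-(3-methylfuran-2-yl)pentanamide | Cc1ccoc1[C@H](O[Si](C)(C)C(C)(C)C)C[C@@H](C)CC(=O)N(C)OC | intermediate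
8 | (3R,5R)-5-[(tert-butyldimethylsilyl)oxy]-2-chloro-N-methoxy-N,3-dimethyl-5-(3-methylfuran-2-yl)pentanamide, C2 epimers | Cc1ccoc1[C@H](O[Si](C)(C)C(C)(C)C)C[C@@H](C)C(Cl)C(=O)N(C)OC | intermediate
9 | (4R,6R)-6-[(tert-butyldimethylsilyl)oxy]-3-chloro-4-methyl-6-(3-methylfuran-2-yl)hexan-2-one, C3 epimers | Cc1ccoc1[C@H](O[Si](C)(C)C(C)(C)C)C[C@@H](C)C(Cl)C(C)=O | intermediate
10 | oxyallyl (2-oxidoallyl) cation derived from 9 | Cc1ccoc1[C@H](O[Si](C)(C)C(C)(C)C)C[C@@H](C)[CH+]C(=C)[O-] | intermediate (not isolated)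
11 | 2-[(tert-butyldimethylsilyl)oxy]-1,8-epoxy-11,12,13-trinorguai-9-en-6-one; silyloxy cis to the oxygen bridge, 4-methyl trans to the silyloxy group, H-5 trans to the bridge | CC1=C[C@@H]2CC(=O)[C@H]3[C@H](C)C[C@@H](O[Si](C)(C)C(C)(C)C)[C@]13O2 | intermediate
12 | 2-[(tert-butyldimethylsilyl)oxy]-1,8-epoxy-11,12,13-trinorguaia-4,9-dien-6-one | CC1=C[C@@H]2CC(=O)C3=C(C)C[C@@H](O[Si](C)(C)C(C)(C)C)[C@]13O2 | intermediate
13 | ethyl glyoxylate | CCOC(=O)C=O | starting material
14 | ethyl 2-[(tert-butyldimethylsilyl)oxy]-1,8-epoxy-11-hydroxy-6-oxo-13-norguaia-4,9-dien-12-oate (aldol adduct, C7/C11 mixture) | CC1=C[C@@H]2C(C(O)C(=O)OCC)C(=O)C3=C(C)C[C@@H](O[Si](C)(C)C(C)(C)C)[C@]13O2 | intermediate (not isolated)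
15 | 11-methanesulfonate of 14 | CC1=C[C@@H]2C(C(OS(C)(=O)=O)C(=O)OCC)C(=O)C3=C(C)C[C@@H](O[Si](C)(C)C(C)(C)C)[C@]13O2 | intermediate (not isolated)
16 | ethyl (E)-2-[(tert-butyldimethylsilyl)oxy]-1,8-epoxy-6-oxo-13-norguaia-4,7(11),9-trien-12-oate | CC1=C[C@@H]2/C(=C\C(=O)OCC)C(=O)C3=C(C)C[C@@H](O[Si](C)(C)C(C)(C)C)[C@]13O2 | intermediate
17 | ethyl 2-[(tert-butyldimethylsilyl)oxy]-1,8-epoxy-6-oxo-13-norguai-4-en-12-oate; H-7 and H-10 cis to the oxygen bridge | C[C@@H]1C[C@@H]2[C@H](CC(=O)OCC)C(=O)C3=C(C)C[C@@H](O[Si](C)(C)C(C)(C)C)[C@]13O2 | intermediate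
18 | (R)-citronellal | CC(C)=CCC[C@@H](C)CC=O | starting material
19 | (4R)-4,8-dimethylnon-7-en-2-ol, C2 epimers | CC(C)=CCC[C@@H](C)CC(C)O | intermediate
20 | (4R)-4-methylheptane-1,6-diol, C6 epimers | OCCC[C@@H](C)CC(C)O | intermediate
21 | (4R)-7-[(tert-butyldiphenylsilyl)oxy]-4-methylheptan-2-ol, C2 epimers | CC(O)C[C@H](C)CCCO[Si](c1ccccc1)(c1ccccc1)C(C)(C)C | intermediate
22 | (4R)-7-[(tert-butyldiphenylsilyl)oxy]-4-methylheptan-2-one | CC(=O)C[C@H](C)CCCO[Si](c1ccccc1)(c1ccccc1)C(C)(C)C | intermediate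
23 | ethyl (E)-4-oxobut-2-enoate | CCOC(=O)/C=C/C=O | starting material
24 | di[(+)-isopinocampheyl]boron enolate of 22 (methyl side; configuration of the isopinocampheyl groups not written in the SMILES) | C=C(OB(C1CC2CC(C1C)C2(C)C)C1CC2CC(C1C)C2(C)C)C[C@H](C)CCCO[Si](c1ccccc1)(c1ccccc1)C(C)(C)C | intermediate (not isolated)
25 | ethyl (2E,4S,8R)-11-[(tert-butyldiphenylsilyl)oxy]-4-hydroxy-8-methyl-6-oxoundec-2-enoate | CCOC(=O)/C=C/[C@@H](O)CC(=O)C[C@H](C)CCCO[Si](c1ccccc1)(c1ccccc1)C(C)(C)C | intermediate
26 | ethyl (4S,8R)-11-[(tert-butyldiphenylsilyl)oxy]-3-(1,3-dioxolan-2-yl)-4-hydroxy-8-methyl-6-oxoundecanoate, C3 epimers | CCOC(=O)CC(C1OCCO1)[C@@H](O)CC(=O)C[C@H](C)CCCO[Si](c2ccccc2)(c2ccccc2)C(C)(C)C | intermediate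
27 | γ-lactone of 26 (4-(1,3-dioxolan-2-yl)-5-(2-oxoalkyl)dihydrofuran-2-one) | O=C1CC(C2OCCO2)[C@H](CC(=O)C[C@H](C)CCCO[Si](c3ccccc3)(c3ccccc3)C(C)(C)C)O1 | intermediate (not isolated)
28 | keto aldehyde (4-formyl lactone from 27) | O=CC1CC(=O)O[C@H]1CC(=O)C[C@H](C)CCCO[Si](c2ccccc2)(c2ccccc2)C(C)(C)C | intermediate (not isolated)
29 | (3aR,7aS)-5-[(2R)-5-[(tert-butyldiphenylsilyl)oxy]pentan-2-yl]-3a,7a-dihydro-1-benzofuran-2,6(3H,7H)-dione | C1C(=O)O[C@H]2CC(=O)C([C@H](C)CCCO[Si](c3ccccc3)(c3ccccc3)C(C)(C)C)=C[C@H]21 | intermediate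
30 | (3aR,6R,7aS)-5-[(2R)-5-[(tert-butyldiphenylsilyl)oxy]pentan-2-yl]-6-hydroxy-6-methyl-3a,6,7,7a-tetrahydro-1-benzofuran-2(3H)-one | C1C(=O)O[C@H]2C[C@@](C)(O)C([C@H](C)CCCO[Si](c3ccccc3)(c3ccccc3)C(C)(C)C)=C[C@H]21 | intermediate
31 | 6-O-triethylsilyl ether of 30 | C1C(=O)O[C@H]2C[C@@](C)(O[Si](CC)(CC)CC)C([C@H](C)CCCO[Si](c3ccccc3)(c3ccccc3)C(C)(C)C)=C[C@H]21 | intermediate
32 | 3-[(dimethylamino)methyl] derivative of 31 (Mannich base, C3 epimers) | CN(C)CC1C(=O)O[C@H]2C[C@@](C)(O[Si](CC)(CC)CC)C([C@H](C)CCCO[Si](c3ccccc3)(c3ccccc3)C(C)(C)C)=C[C@H]21 | intermediate (not isolated)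
33 | trimethylammonium iodide of 32 | C[N+](C)(C)CC1C(=O)O[C@H]2C[C@@](C)(O[Si](CC)(CC)CC)C([C@H](C)CCCO[Si](c3ccccc3)(c3ccccc3)C(C)(C)C)=C[C@H]21.[I-] | intermediate (not isolated)
34 | (3aS,6R,7aS)-5-[(2R)-5-[(tert-butyldiphenylsilyl)oxy]pentan-2-yl]-6-methyl-3-methylidene-6-[(triethylsilyl)oxy]-3a,6,7,7a-tetrahydro-1-benzofuran-2(3H)-one | C=C1C(=O)O[C@H]2C[C@@](C)(O[Si](CC)(CC)CC)C([C@H](C)CCCO[Si](c3ccccc3)(c3ccccc3)C(C)(C)C)=C[C@H]21 | intermediate
35 | ethyl 2-[(tert-butyldimethylsilyl)oxy]-6-oxo-8-[(trimethylsilyl)oxy]-13-norguaia-1(5),3-dien-12-oate | C[C@@H]1C[C@@H](O[Si](C)(C)C)[C@H](CC(=O)OCC)C(=O)C2=C1[C@H](O[Si](C)(C)C(C)(C)C)C=C2C | intermediate (not isolated)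
36 | Diels–Alder adduct of 35 and 34 (norbornene, C4=C5, 6-ketone; 8-O-trimethylsilyl, 2-O-tert-butyldimethylsilyl, ethyl C12 ester; 10′-O-triethylsilyl, 1′-O-tert-butyldiphenylsilyl) | CCOC(=O)C[C@H]1[C@H](O[Si](C)(C)C)C[C@@H](C)[C@]23C[C@]4(C(=O)O[C@H]5C[C@@](C)(O[Si](CC)(CC)CC)C([C@H](C)CCCO[Si](c6ccccc6)(c6ccccc6)C(C)(C)C)=C[C@H]54)[C@H](C(C)=C2C1=O)[C@H]3O[Si](C)(C)C(C)(C)C | intermediate
37 | 8-hydroxy ester from 36 | CCOC(=O)C[C@H]1[C@H](O)C[C@@H](C)[C@]23C[C@]4(C(=O)O[C@H]5C[C@@](C)(O[Si](CC)(CC)CC)C([C@H](C)CCCO[Si](c6ccccc6)(c6ccccc6)C(C)(C)C)=C[C@H]54)[C@H](C(C)=C2C1=O)[C@H]3O[Si](C)(C)C(C)(C)C | intermediate (not isolated)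
38 | 6-oxo-12,8-olide of the adduct (trans-fused lactone, 11,13-dihydro, tris-silyl) | C1C(=O)O[C@@H]2C[C@@H](C)[C@]34C[C@]5(C(=O)O[C@H]6C[C@@](C)(O[Si](CC)(CC)CC)C([C@H](C)CCCO[Si](c7ccccc7)(c7ccccc7)C(C)(C)C)=C[C@H]65)[C@H](C(C)=C3C(=O)[C@@H]12)[C@H]4O[Si](C)(C)C(C)(C)C | intermediate
39 | 6-hydroxy compound from 38 (C6 epimers) | C1C(=O)O[C@@H]2C[C@@H](C)[C@]34C[C@]5(C(=O)O[C@H]6C[C@@](C)(O[Si](CC)(CC)CC)C([C@H](C)CCCO[Si](c7ccccc7)(c7ccccc7)C(C)(C)C)=C[C@H]65)[C@H](C(C)=C3C(O)[C@@H]12)[C@H]4O[Si](C)(C)C(C)(C)C | intermediate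
40 | 6-O-(imidazol-1-ylthiocarbonyl) derivative of 39 | C1C(=O)O[C@@H]2C[C@@H](C)[C@]34C[C@]5(C(=O)O[C@H]6C[C@@](C)(O[Si](CC)(CC)CC)C([C@H](C)CCCO[Si](c7ccccc7)(c7ccccc7)C(C)(C)C)=C[C@H]65)[C@H](C(C)=C3C(OC(=S)n8ccnc8)[C@@H]12)[C@H]4O[Si](C)(C)C(C)(C)C | intermediate
41 | 6-deoxy 11,13-dihydro compound (tris-silyl) | C1C(=O)O[C@@H]2C[C@@H](C)[C@]34C[C@]5(C(=O)O[C@H]6C[C@@](C)(O[Si](CC)(CC)CC)C([C@H](C)CCCO[Si](c7ccccc7)(c7ccccc7)C(C)(C)C)=C[C@H]65)[C@H](C(C)=C3C[C@@H]12)[C@H]4O[Si](C)(C)C(C)(C)C | intermediate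
42 | 11-[(dimethylamino)methyl] derivative of 41 (C11 epimers) | CN(C)CC1C(=O)O[C@@H]2C[C@@H](C)[C@]34C[C@]5(C(=O)O[C@H]6C[C@@](C)(O[Si](CC)(CC)CC)C([C@H](C)CCCO[Si](c7ccccc7)(c7ccccc7)C(C)(C)C)=C[C@H]65)[C@H](C(C)=C3C[C@@H]12)[C@H]4O[Si](C)(C)C(C)(C)C | intermediate (not isolated)
43 | trimethylammonium iodide of 42 | C[N+](C)(C)CC1C(=O)O[C@@H]2C[C@@H](C)[C@]34C[C@]5(C(=O)O[C@H]6C[C@@](C)(O[Si](CC)(CC)CC)C([C@H](C)CCCO[Si](c7ccccc7)(c7ccccc7)C(C)(C)C)=C[C@H]65)[C@H](C(C)=C3C[C@@H]12)[C@H]4O[Si](C)(C)C(C)(C)C.[I-] | intermediate (not isolated)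
44 | 2-O-tert-butyldimethylsilyl, 10′-O-triethylsilyl, 1′-O-tert-butyldiphenylsilyl ether of triol 45 | C=C1C(=O)O[C@@H]2C[C@@H](C)[C@]34C[C@]5(C(=O)O[C@H]6C[C@@](C)(O[Si](CC)(CC)CC)C([C@H](C)CCCO[Si](c7ccccc7)(c7ccccc7)C(C)(C)C)=C[C@H]65)[C@H](C(C)=C3C[C@@H]12)[C@H]4O[Si](C)(C)C(C)(C)C | intermediate
45 | triol (bis-deacetyl target: 2-OH, 10′-OH, 1′-OH) | C=C1C(=O)O[C@@H]2C[C@@H](C)[C@]34C[C@]5(C(=O)O[C@H]6C[C@@](C)(O)C([C@H](C)CCCO)=C[C@H]65)[C@H](C(C)=C3C[C@@H]12)[C@H]4O | intermediate
46 | CNP0257312.1 | C=C1C(=O)O[C@@H]2C[C@@H](C)[C@]34C[C@]5(C(=O)O[C@H]6C[C@@](C)(O)C([C@H](C)CCCOC(C)=O)=C[C@H]65)[C@H](C(C)=C3C[C@@H]12)[C@H]4OC(C)=O | target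

**Totals**
Total step count: 28. Longest linear sequence: 18 steps (1 to 46 through 17; the branch from 18 through 34 is equally long).

**Steps most likely to fail**

Step 21. The silyl enol ether may form on the C7 side, so that the bridge opens in the wrong direction and the oxygen stays on C1; the diene may undergo 1,5-hydrogen shift before it is captured; or 34 may add anti to the bulky silyloxy group. Fallback, from 17 back to 38: the Lewis-acid opening is replaced by the base-induced β-elimination known for 8-oxabicyclo[3.2.1]octan-3-ones. With DBU (0.3 equiv) and 34 in toluene at 40 °C, enolisation is reversible and a wrong-direction opening gives a tertiary alkoxide that can add back to its enone. Opening at C1 gives a C8 alkoxide that lactonises irreversibly onto the ester arm, forming the lactone diene F1, and the thermal Diels–Alder reaction of F1 with 34 gives 38 directly.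

Step 7. The oxyallyl cation may be captured by trifluoroethanol or lost through Favorskii-type contraction, or the relay from the carbinol to the furan face may be weak. Fallback, from 9 back to 11: the kinetic triethylsilyl enol ether F2 is made with LiN(SiMe3)2 and Et3SiCl in THF at −78 °C and ionised with AgBF4 in CH2Cl2 at −78 °C. The 2-silyloxyallyl cation formed in a non-nucleophilic solvent undergoes the same intramolecular (4+3) cycloaddition, a known reaction of 2-silyloxyallyl halides, and the colder transition state should sharpen the allylic-strain relay.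

Step 8. Enolisation toward C5 may be slow, since that hydrogen is poorly aligned with the carbonyl, and the enone may be oxidised further. Fallback, from 8 back to 12: a second chlorination (LiN(i-Pr)2, N-chlorosuccinimide) gives the 2,2-dichloro amide F3, and MeMgBr gives the dichloro ketone F4. The chloro-substituted oxyallyl cation (Et3N, CF3CH2OH, known for polychloro ketones) gives the 5-chloro cycloadduct F5, and dehydrochlorination with LiBr and Li2CO3 in DMF at 100 °C can only give the C4–C5 enone 12.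

Further compounds
F1 | step 21 | 2-[(tert-butyldimethylsilyl)oxy]-6-oxo-13-norguaia-1(5),3-dien-12,8-olide (lactone diene, not isolated) | C1C(=O)O[C@@H]2C[C@@H](C)C3=C(C(C)=C[C@H]3O[Si](C)(C)C(C)(C)C)C(=O)[C@@H]12
F2 | step 7 | triethylsilyl enol ether of 9 (3-chloro-2-silyloxy-1-alkene) | Cc1ccoc1[C@H](O[Si](C)(C)C(C)(C)C)C[C@@H](C)C(Cl)C(=C)O[Si](CC)(CC)CC
F3 | step 8 | 2,2-dichloro analogue of amide 8 | Cc1ccoc1[C@H](O[Si](C)(C)C(C)(C)C)C[C@@H](C)C(Cl)(Cl)C(=O)N(C)OC
F4 | step 8 | 3,3-dichloro analogue of ketone 9 | Cc1ccoc1[C@H](O[Si](C)(C)C(C)(C)C)C[C@@H](C)C(Cl)(Cl)C(C)=O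
F5 | step 8 | 5-chloro analogue of cycloadduct 11 | CC1=C[C@@H]2CC(=O)C3(Cl)[C@H](C)C[C@@H](O[Si](C)(C)C(C)(C)C)[C@]13O2
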